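The route rests on cutting O1–C8a in pyran ring C of the ether-bound third flavan unit, together with the C5–O and C7–O bonds of its ring A. C5, C7 and C8a are mutually meta, and C5 and C8a flank C4a symmetrically, so ring A is carried as a 2,4,6-trifluorophenyl group. This electron-poor mask can neither ionise at C4 nor act as a carbon nucleophile, so the epicatechin-(4β→8)-epicatechin C4 cation is taken up at oxygen only. In one operation the C2 alkoxide then displaces either ortho fluorine, with C2, C3 and C4 untouched, and benzyl oxide replaces the other two. The precursor is an acyclic silylated 1,3-diarylpropanetriol ether.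

Key step: step 13

Remark on the chemistry: flavan numbering (O1, C2, C3, C4, C4a, C5–C8, C8a, primed B-ring positions) is used for all three units, called top, middle and third unit. The SMILES is read as follows: top unit (2R,3R,4R) and middle unit (2R,3R,4S), both epicatechin-type with 4β bonds, and third unit (2S,3S,4S), that is 2,3-cis-3,4-cis. DMI is 1,3-dimethyl-2-imidazolidinone.

Step 1
Reactants: 1 (−)-epicatechin
Product: 2 3,5,7,3',4'-penta-O-benzyl-(−)-epicatechin
Conditions: BnBr (6 equiv), NaH, DMF, −10 °C to rt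
Reagents that add atoms: benzyl bromide, BrCc1ccccc1
Why: Williamson ether synthesis on all five hydroxyl groups; with the halide present from the start and at low temperature the phenoxides should be capped before ring opening to the B-ring quinone methide can epimerise C2, so (2R,3R) is kept.

Step 2
Reactants: 2 3,5,7,3',4'-penta-O-benzyl-(−)-epicatechin
Product: 3 (2R,3R,4S)-4β-(2-ethoxyethoxy)-3,5,7,3',4'-penta-O-benzylepicatechin
Conditions: DDQ, 2-ethoxyethanol, CH2Cl2, rt
Reagents that add atoms: 2-ethoxyethanol, CCOCCO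
Why: DDQ-mediated oxidative benzylic C–H alkoxylation: hydride loss from C4 gives the cation stabilised by ring A, and the alcohol should add from the β face, anti to the 2α-aryl and 3α-benzyloxy groups, which sets C4 as 4β (3,4-trans).

Step 3
Reactants: 3 4β-(2-ethoxyethoxy)-penta-O-benzylepicatechin
Product: 4 8-bromo-4β-(2-ethoxyethoxy)-3,5,7,3',4'-penta-O-benzylepicatechin
Conditions: NBS (1.0 equiv), CH2Cl2, −78 to −20 °C
Reagents that add atoms: N-bromosuccinimide, O=C1CCC(=O)N1Br
Why: Electrophilic aromatic bromination, which on 5,7-di-O-benzylflavans should go to C8, the most nucleophilic position of ring A, and blocks it so that 4 cannot act as a nucleophile later.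

Step 4
Reactants: 3 4β-(2-ethoxyethoxy)-penta-O-benzylepicatechin
Product: 5 4β-(2,6-dimethylphenylthio)-3,5,7,3',4'-penta-O-benzylepicatechin
Conditions: 2,6-dimethylbenzenethiol (excess), BF3·OEt2, CH2Cl2, −78 °C
Reagents that add atoms: 2,6-dimethylbenzenethiol, Cc1cccc(C)c1S
Why: Lewis acid promoted SN1 exchange at C4 (thiolysis of a 4-alkoxyflavan): BF3 ionises the chelating alkoxy group, the excess of soft thiol outruns self-condensation at C8, and β attack anti to the C2 and C3 groups keeps the 3,4-trans pattern.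

Step 5
Reactants: 4 8-bromo-4β-(2-ethoxyethoxy)-penta-O-benzylepicatechin; 5 4β-(2,6-dimethylphenylthio)-penta-O-benzylepicatechin
Product: 6 8-bromo-penta-O-benzylepicatechin-(4β→8)-4β-(2,6-dimethylphenylthio)-penta-O-benzylepicatechin
Conditions: BF3·OEt2, 4 Å molecular sieves, CH2Cl2, −78 to −30 °C
Reagents that add atoms: none
Why: Friedel–Crafts type flavan C4 to C8 coupling under orthogonal activation: the hard Lewis acid ionises only the C4–O group of 4 and leaves the C4–S group of 5 alone, C8 of 5 is the most nucleophilic free position, the bromine stops 4 from self-condensing, and β attack sets the new C4 stereocentre 3,4-trans.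

Step 6
Reactants: 7 (R)-4-benzyl-2-oxazolidinone; 8 benzyloxyacetyl chloride
Product: 9 (R)-4-benzyl-3-(benzyloxyacetyl)-2-oxazolidinone
Conditions: Et3N, DMAP (cat.), CH2Cl2, 0 °C to rt
Reagents that add atoms: none
Why: N-acylation of the oxazolidinone by the acid chloride under DMAP catalysis; no stereocentre is touched.

Step 7
Reactants: 9 (R)-4-benzyl-3-(benzyloxyacetyl)-2-oxazolidinone; 10 3,4-bis(benzyloxy)benzaldehyde
Product: 12 (R)-4-benzyl-3-[(2R,3S)-2-benzyloxy-3-(3,4-dibenzyloxyphenyl)-3-hydroxypropanoyl]-2-oxazolidinone, via Z-dibutylboron enolate 11 (not isolated)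
Conditions: Bu2BOTf, Et3N, CH2Cl2, −78 to 0 °C; 10, −78 to 0 °C; then MeOH, pH 7 buffer, H2O2
Reagents that add atoms: none
Why: Evans syn-aldol reaction of a glycolate imide: the Z boron enolate reacts through a closed chair transition state on the face away from the benzyl group of the (R)-auxiliary, which sets the future C3 (R at this stage) and C2 (S) as the syn pair.

Step 8
Reactants: 12 syn-aldol imide
Product: 13 (2R,3S)-2-benzyloxy-3-[3,4-bis(benzyloxy)phenyl]-3-hydroxy-N-methoxy-N-methylpropanamide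
Conditions: MeNHOMe·HCl, AlMe3, THF, −10 °C to rt
Reagents that add atoms: N,O-dimethylhydroxylamine hydrochloride, CNOC.Cl
Why: Weinreb transamidation with the aluminium amide, helped by the free β-hydroxyl group, removes the auxiliary without touching the two stereocentres.

Step 9
Reactants: 13 β-hydroxy Weinreb amide
Product: 14 (2R,3S)-2-benzyloxy-3-[3,4-bis(benzyloxy)phenyl]-N-methoxy-N-methyl-3-(triethylsilyloxy)propanamide
Conditions: Et3SiCl, imidazole, CH2Cl2, 0 °C to rt
Reagents that add atoms: chlorotriethylsilane, CC[Si](CC)(CC)Cl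
Why: Standard silylation of the only free hydroxyl group; the silyl ether masks the oxygen at C2 until step 13 and does not chelate in step 11.

Step 10
Reactants: 14 silylated Weinreb amide; 15 1,3,5-trifluorobenzene
Product: 17 (2R,3S)-2-benzyloxy-3-[3,4-bis(benzyloxy)phenyl]-3-(triethylsilyloxy)-1-(2,4,6-trifluorophenyl)propan-1-one, via 2,4,6-trifluorophenyllithium 16 (not isolated)
Conditions: 15, n-BuLi, THF, −78 °C; then 14, −78 °C; quench with pH 7 buffer at −78 °C
Reagents that add atoms: none
Why: Ortho-lithiation of the fluoroarene (all three C–H positions are equivalent) and Weinreb ketone synthesis; the chelated tetrahedral adduct stops over-addition, and keeping the temperature below −70 °C avoids loss of LiF to the aryne and epimerisation at the α-carbon.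

Step 11
Reactants: 17 α-benzyloxy trifluorophenyl ketone
Product: 18 (1S,2S,3S)-2-benzyloxy-3-[3,4-bis(benzyloxy)phenyl]-3-(triethylsilyloxy)-1-(2,4,6-trifluorophenyl)propan-1-ol (C2/C3 syn, C3/C4 anti in flavan numbering)
Conditions: Zn(BH4)2, Et2O, −78 to −30 °C
Reagents that add atoms: none
Why: Cram-chelate controlled reduction of an α-alkoxy ketone: zinc ties the carbonyl oxygen to the α-benzyloxy oxygen and hydride should come from the side of the α-hydrogen, which sets C4 (S) anti to C3.

Step 12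
Reactants: 6 dimer thioether; 18 trifluorophenyl carbinol
Product: 19 acyclic ether: the C4 oxygen of 18 bound to C4β of the middle unit of the 8-bromo-deca-O-benzyl dimer
Conditions: I2, Ag2O, 4 Å molecular sieves, CH2Cl2, −78 to −20 °C
Reagents that add atoms: none
Why: Thiophile-promoted SN1 etherification at flavan C4 (the soft counterpart of step 5, akin to thioglycoside activation): iodine and silver remove the arylthio group while Ag2O keeps the medium free of acid, the hydroxyl group of 18 is the only nucleophile because its fluorinated ring is inert and C8 of the top unit is blocked, attack anti to the 2α-aryl and 3α-benzyloxy groups should give the 4β ether, and the carbinol centre of 18 keeps its configuration because its C–O bond is not broken.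

Step 13
Reactants: 19 acyclic trifluorophenyl ether
Product: 21 8-bromo-pentadeca-O-benzyl derivative of the target (ring C of the third unit closed; ring A 5,7-dibenzyloxylated), via 5,7-difluorochroman trimer 20 (not isolated)
Conditions: CsF (0.2 equiv), 18-crown-6 (0.2 equiv), DMI, 40 °C; then BnOH/KH (premixed, 10 equiv), 18-crown-6, 105 °C, one pot
Reagents that add atoms: benzyl alcohol, OCc1ccccc1
Why: Fluoride takes the triethylsilyl group from the oxygen at C2, the free alkoxide adds to an ortho C–F carbon of the trifluorophenyl ring, and the Meisenheimer adduct expels fluoride, which desilylates the next molecule, so a catalytic amount of CsF should carry the closure to 20 under almost neutral conditions. The closest known reaction type is the intramolecular nucleophilic aromatic substitution of a fluoroarene by a benzylic alkoxide that closes the pyran ring of flavan-3-ols, joined here to the fluoride-catalysed arylation of silyl ethers. Ring C of the third unit closes by a formally 6-exo-trig addition–elimination that forms O1–C8a. No stereocentre is formed and no bond at C2, C3 or C4 is broken, so the syn,anti triad set in steps 7 and 11 becomes the (2S)-2,3-cis-3,4-cis pattern with the C2 aryl and C4 ether groups pseudo-equatorial and the C3 benzyloxy group axial. The step needs chemoselectivity, secured because every other hydroxyl group is a benzyl ether (so the oxygen at C3 cannot close a five-membered ring), and it needs no regioselectivity because rotation about C4–C4a exchanges the two ortho fluorines; the closure is run before benzyl oxide is added so that the ortho positions cannot both be used up. The remaining fluorines at C5 and C7 are meta to every oxygen donor, so their Meisenheimer adducts are not destabilised and BnOK should replace both on heating, while the C8 bromide (no ortho hydrogen, electron-rich ring) and all ether bonds should be inert to the base.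

Step 14
Reactants: 21 8-bromo-pentadeca-O-benzyl trimer
Product: 22 target CNP0310719.1
Conditions: H2 (1 atm), Pd(OH)2/C, Et3N (1.2 equiv), THF/MeOH/H2O, rt
Reagents that add atoms: none
Why: Catalytic hydrogenolysis removes the fifteen primary O-benzyl groups and the C8 bromine in one operation; the amine takes up HBr so that the acid-labile C4–O–C4 ether and the C4–C8 bond are not ionised, and the hindered secondary benzylic C–O bonds (C2–O1, C4–O) should react much more slowly than the primary benzyl ethers.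

Compound list
1 | (−)-epicatechin, (2R,3R) | Oc1cc(O)c2c(c1)O[C@H](c1ccc(O)c(O)c1)[C@H](O)C2 | starting material
2 | 3,5,7,3',4'-penta-O-benzyl-(−)-epicatechin | c3ccccc3COc1cc(OCc3ccccc3)c2c(c1)O[C@H](c1ccc(OCc3ccccc3)c(OCc3ccccc3)c1)[C@H](OCc3ccccc3)C2 | intermediate
3 | (2R,3R,4S)-4β-(2-ethoxyethoxy)-penta-O-benzylepicatechin | c3ccccc3COc1cc(OCc3ccccc3)c2c(c1)O[C@H](c1ccc(OCc3ccccc3)c(OCc3ccccc3)c1)[C@H](OCc3ccccc3)[C@H]2OCCOCC | intermediate
4 | 8-bromo-4β-(2-ethoxyethoxy)-penta-O-benzylepicatechin | c3ccccc3COc1cc(OCc3ccccc3)c2c(c1Br)O[C@H](c1ccc(OCc3ccccc3)c(OCc3ccccc3)c1)[C@H](OCc3ccccc3)[C@H]2OCCOCC | intermediate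
5 | 4β-(2,6-dimethylphenylthio)-penta-O-benzylepicatechin | c3ccccc3COc1cc(OCc3ccccc3)c2c(c1)O[C@H](c1ccc(OCc3ccccc3)c(OCc3ccccc3)c1)[C@H](OCc3ccccc3)[C@H]2Sc1c(C)cccc1C | intermediate
6 | 8-bromo-penta-O-benzylepicatechin-(4β→8)-4β-(2,6-dimethylphenylthio)-penta-O-benzylepicatechin | c3ccccc3COc1cc(OCc3ccccc3)c2c(c1Br)O[C@H](c1ccc(OCc3ccccc3)c(OCc3ccccc3)c1)[C@H](OCc3ccccc3)[C@H]2c1c(OCc3ccccc3)cc(OCc3ccccc3)c2c1O[C@H](c1ccc(OCc3ccccc3)c(OCc3ccccc3)c1)[C@H](OCc3ccccc3)[C@H]2Sc1c(C)cccc1C | intermediate
7 | (R)-4-benzyl-2-oxazolidinone | O=C1N[C@H](Cc2ccccc2)CO1 | starting material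
8 | benzyloxyacetyl chloride | O=C(Cl)COCc1ccccc1 | starting material
9 | (R)-4-benzyl-3-(benzyloxyacetyl)-2-oxazolidinone | O=C1OC[C@@H](Cc2ccccc2)N1C(=O)COCc1ccccc1 | intermediate
10 | 3,4-bis(benzyloxy)benzaldehyde | O=Cc1ccc(OCc2ccccc2)c(OCc2ccccc2)c1 | starting material
11 | Z-dibutylboron enolate of 9 | CCCCB(CCCC)O/C(=C\OCc1ccccc1)N1C(=O)OC[C@H]1Cc1ccccc1 | intermediate
12 | (R)-4-benzyl-3-[(2R,3S)-2-benzyloxy-3-(3,4-dibenzyloxyphenyl)-3-hydroxypropanoyl]-2-oxazolidinone | O=C1OC[C@@H](Cc2ccccc2)N1C(=O)[C@H](OCc1ccccc1)[C@@H](O)c1ccc(OCc2ccccc2)c(OCc2ccccc2)c1 | intermediate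
13 | (2R,3S)-2-benzyloxy-3-[3,4-bis(benzyloxy)phenyl]-3-hydroxy-N-methoxy-N-methylpropanamide | CON(C)C(=O)[C@H](OCc1ccccc1)[C@@H](O)c1ccc(OCc2ccccc2)c(OCc2ccccc2)c1 | intermediate
14 | 3-O-triethylsilyl ether of 13 | CON(C)C(=O)[C@H](OCc1ccccc1)[C@@H](O[Si](CC)(CC)CC)c1ccc(OCc2ccccc2)c(OCc2ccccc2)c1 | intermediate
15 | 1,3,5-trifluorobenzene | Fc1cc(F)cc(F)c1 | starting material
16 | 2,4,6-trifluorophenyllithium | [Li]c1c(F)cc(F)cc1F | intermediate
17 | (2R,3S)-2-benzyloxy-3-[3,4-bis(benzyloxy)phenyl]-3-(triethylsilyloxy)-1-(2,4,6-trifluorophenyl)propan-1-one | O=C(c1c(F)cc(F)cc1F)[C@H](OCc1ccccc1)[C@@H](O[Si](CC)(CC)CC)c1ccc(OCc2ccccc2)c(OCc2ccccc2)c1 | intermediate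
18 | (1S,2S,3S)-2-benzyloxy-3-[3,4-bis(benzyloxy)phenyl]-3-(triethylsilyloxy)-1-(2,4,6-trifluorophenyl)propan-1-ol | O[C@@H](c1c(F)cc(F)cc1F)[C@H](OCc1ccccc1)[C@@H](O[Si](CC)(CC)CC)c1ccc(OCc2ccccc2)c(OCc2ccccc2)c1 | intermediate
19 | acyclic ether of 18 at C4β of the middle unit of the 8-bromo-deca-O-benzyl dimer | c3ccccc3COc1cc(OCc3ccccc3)c2c(c1Br)O[C@H](c1ccc(OCc3ccccc3)c(OCc3ccccc3)c1)[C@H](OCc3ccccc3)[C@H]2c1c(OCc3ccccc3)cc(OCc3ccccc3)c2c1O[C@H](c1ccc(OCc3ccccc3)c(OCc3ccccc3)c1)[C@H](OCc3ccccc3)[C@H]2O[C@@H](c1c(F)cc(F)cc1F)[C@H](OCc3ccccc3)[C@@H](O[Si](CC)(CC)CC)c1ccc(OCc3ccccc3)c(OCc3ccccc3)c1 | intermediate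
20 | trimer with closed third unit, (2S,3S,4S)-3-benzyloxy-2-(3,4-dibenzyloxyphenyl)-5,7-difluorochroman-4-yl ether | c3ccccc3COc1cc(OCc3ccccc3)c2c(c1Br)O[C@H](c1ccc(OCc3ccccc3)c(OCc3ccccc3)c1)[C@H](OCc3ccccc3)[C@H]2c1c(OCc3ccccc3)cc(OCc3ccccc3)c2c1O[C@H](c1ccc(OCc3ccccc3)c(OCc3ccccc3)c1)[C@H](OCc3ccccc3)[C@H]2O[C@H]1c2c(F)cc(F)cc2O[C@@H](c2ccc(OCc3ccccc3)c(OCc3ccccc3)c2)[C@H]1OCc3ccccc3 | intermediate
21 | 8-bromo-pentadeca-O-benzyl derivative of the target | c3ccccc3COc1cc(OCc3ccccc3)c2c(c1Br)O[C@H](c1ccc(OCc3ccccc3)c(OCc3ccccc3)c1)[C@H](OCc3ccccc3)[C@H]2c1c(OCc3ccccc3)cc(OCc3ccccc3)c2c1O[C@H](c1ccc(OCc3ccccc3)c(OCc3ccccc3)c1)[C@H](OCc3ccccc3)[C@H]2O[C@H]1c2c(OCc3ccccc3)cc(OCc3ccccc3)cc2O[C@@H](c2ccc(OCc3ccccc3)c(OCc3ccccc3)c2)[C@H]1OCc3ccccc3 | intermediate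
22 | CNP0310719.1, epicatechin-(4β→8)-epicatechin 4β-yl ether of (2S,3S,4S)-2-(3,4-dihydroxyphenyl)chroman-3,4,5,7-tetraol | Oc1cc(O)c2c(c1)O[C@H](c1ccc(O)c(O)c1)[C@H](O)[C@H]2c1c(O)cc(O)c2c1O[C@H](c1ccc(O)c(O)c1)[C@H](O)[C@H]2O[C@H]1c2c(O)cc(O)cc2O[C@@H](c2ccc(O)c(O)c2)[C@H]1O | target

Total step count: 14. Longest linear sequence: 9 steps (steps 6 to 14).

Steps most likely to fail

Step 13.
- **Risk:** Substitution of the C5 fluorine may be slow, because it lies next to the bulky C4 ether. Long heating with benzyl oxide could then leave the exchange incomplete or strip aryl benzyl groups.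
- **Fallback:** It sets out from 14 and 15 and comes back at 21. Both benzyloxy groups are placed on ring A before the ring is attached.
  - 15 with two equivalents of BnONa (DMI, 90 °C) should give 1,3-bis(benzyloxy)-5-fluorobenzene F1.
  - NBS should brominate para to one benzyloxy group and next to fluorine, giving 2-bromo-1,5-bis(benzyloxy)-3-fluorobenzene F2.
  - n-BuLi (THF, −78 °C) gives 2,4-bis(benzyloxy)-6-fluorophenyllithium F3.
  - F3 adds to 14 to give the aryl ketone F4.
  - Zn(BH4)2 should give the anti alcohol F5.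
  - Coupling with 6 under I2/Ag2O as in step 12 gives the acyclic ether F6.
  - TBAF and then KH (DMI, 70 °C) close ring C by the same intramolecular substitution, now of the single fluorine, and lead directly to 21.

Step 12.
- **Risk:** The hindered, weakly nucleophilic acyclic alcohol may capture the hindered C4 cation too slowly. Loss of H3 to the flav-3-ene, uptake of water or ring iodination could then take over.
- **Fallback:** It sets out from 18 and comes back at 20. The ring is closed before the ether is made.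
  - TBAF and then NaH (DMI, rt) should convert 18 into (2S,3S,4S)-3-benzyloxy-2-[3,4-bis(benzyloxy)phenyl]-5,7-difluorochroman-4-ol F7.
  - Only the oxygen at C2 can reach an ortho fluorine, because the oxygen at C4 would have to form a four-membered ring.
  - The 4-hydroxyl group of F7 is tied back in the ring and flanked only by the small 5-fluorine. Its difluorinated ring A is still no carbon nucleophile.
  - Coupling of F7 with 6 under I2/Ag2O gives 20, which is then isolated and treated with BnOK as in the second stage of step 13.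

Step 14.
- **Risk:** The bis-benzylic C4–O–C4 ether may be cleaved along with the benzyl groups, either by hydrogenolysis or by ionisation with acid released from the C–Br bond.
- **Fallback:** It sets out from 21 and comes back at 22. The bromine is removed first in a separate radical step.
  - Bu3SnH and AIBN (toluene, 80 °C) give the bromine-free pentadeca-O-benzyl trimer F8.
  - Hydrogenolysis of F8 (H2, Pd(OH)2/C, THF/MeOH/H2O) then forms no acid and needs no base. It can be stopped as soon as the primary benzyl ethers are gone.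

Further compounds
F1 | step 13 | 1,3-bis(benzyloxy)-5-fluorobenzene | Fc1cc(OCc2ccccc2)cc(OCc2ccccc2)c1
F2 | step 13 | 2-bromo-1,5-bis(benzyloxy)-3-fluorobenzene | Fc1cc(OCc2ccccc2)cc(OCc2ccccc2)c1Br
F3 | step 13 | 2,4-bis(benzyloxy)-6-fluorophenyllithium | [Li]c1c(F)cc(OCc2ccccc2)cc1OCc1ccccc1
F4 | step 13 | 2-benzyloxy-1-[2,4-bis(benzyloxy)-6-fluorophenyl]-3-[3,4-bis(benzyloxy)phenyl]-3-(triethylsilyloxy)propan-1-one, configured as 17 | O=C(c1c(F)cc(OCc2ccccc2)cc1OCc1ccccc1)[C@H](OCc1ccccc1)[C@@H](O[Si](CC)(CC)CC)c1ccc(OCc2ccccc2)c(OCc2ccccc2)c1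
F5 | step 13 | anti alcohol from F4, configured as 18 | O[C@@H](c1c(F)cc(OCc2ccccc2)cc1OCc1ccccc1)[C@H](OCc1ccccc1)[C@@H](O[Si](CC)(CC)CC)c1ccc(OCc2ccccc2)c(OCc2ccccc2)c1
F6 | step 13 | acyclic ether of F5 at C4β of the middle unit of the 8-bromo-deca-O-benzyl dimer | c3ccccc3COc1cc(OCc3ccccc3)c2c(c1Br)O[C@H](c1ccc(OCc3ccccc3)c(OCc3ccccc3)c1)[C@H](OCc3ccccc3)[C@H]2c1c(OCc3ccccc3)cc(OCc3ccccc3)c2c1O[C@H](c1ccc(OCc3ccccc3)c(OCc3ccccc3)c1)[C@H](OCc3ccccc3)[C@H]2O[C@@H](c1c(F)cc(OCc3ccccc3)cc1OCc3ccccc3)[C@H](OCc3ccccc3)[C@@H](O[Si](CC)(CC)CC)c1ccc(OCc3ccccc3)c(OCc3ccccc3)c1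
F7 | step 12 | (2S,3S,4S)-3-benzyloxy-2-[3,4-bis(benzyloxy)phenyl]-5,7-difluorochroman-4-ol | O[C@H]1c2c(F)cc(F)cc2O[C@@H](c2ccc(OCc3ccccc3)c(OCc3ccccc3)c2)[C@H]1OCc3ccccc3
F8 | step 14 | bromine-free pentadeca-O-benzyl derivative of the target | c3ccccc3COc1cc(OCc3ccccc3)c2c(c1)O[C@H](c1ccc(OCc3ccccc3)c(OCc3ccccc3)c1)[C@H](OCc3ccccc3)[C@H]2c1c(OCc3ccccc3)cc(OCc3ccccc3)c2c1O[C@H](c1ccc(OCc3ccccc3)c(OCc3ccccc3)c1)[C@H](OCc3ccccc3)[C@H]2O[C@H]1c2c(OCc3ccccc3)cc(OCc3ccccc3)cc2O[C@@H](c2ccc(OCc3ccccc3)c(OCc3ccccc3)c2)[C@H]1OCc3ccccc3
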